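# Proposed total synthesis of CNP0169816.2 (37) by furanone photocycloaddition and ring-expanding fragmentation

## Analysis of the target

Compound 37 is built from two trans-fused 2,2-dimethyloxepane–cyclohexane bicycles (rings A/B and A'/B') joined through the two-carbon bridge C12–C12'. The numbering used throughout is, for each half: O1, C2 (CMe2), C3 (CH–O), C4, C5, C6 (C–Me) and C7 (CH–O) for the oxepane, C6–C7–C8–C9–C10(Me,O)–C11 for the cyclohexane, and C12 for the bridge carbon on C11; primed locants belong to the half with the free C3' hydroxyl. There are ten stereocentres. C3, C6, C7 and C11 have the same sense in both halves (all S in 37), and the halves differ only at the tertiary carbinol (C10 S, C10' R) and in acylation at C3. In each half the C6 methyl is axial, anti to C7–H (trans ring fusion), cis to the equatorial C12 branch and trans to the C3 oxygen. At C10 the methyl is axial and the acetate equatorial, whereas at C10' the acetate is axial and 1,3-diaxial to the C6' methyl. Functionality is sparse: two tertiary acetates (hard to install, prone to elimination), one secondary acetate, and one secondary alcohol that must be told apart from its acetylated twin. The difficulty is stereochemical and topological: a quaternary C6 flanked by C7 and C11, a seven-membered ether between a secondary and a tertiary carbon, and two diastereomeric halves. The plan rests on one feature: O1', C2', C3', C4' and C7' would form a 2,2-dimethyl-3(2H)-furanone if C4' and C7' were bonded, so ring A' is that furanone with C5'–C6' inserted into its C4'–C7' bond, and ring A likewise.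

## Retrosynthetic reasoning

**37 back to 34 (end game).** The free C3' hydroxyl is carried as a benzyl ether so that one hydrogenation of 36 removes it and saturates the C12=C12' bond. The three acetates of 36 are placed last, on triol 35, which comes from 34 by desilylation. Acetates cannot be present earlier. On C10' of aldehyde 17 an acetoxy group would be axial and anti-periplanar to the enolisable C11'–H and would be lost by elimination. On C10 of sulfone 33 it would sit where the sulfonyl carbanion can reach its carbonyl through a five-membered transition state. Both tertiary oxygens therefore travel as silyl ethers up to 34.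

**34 to 33 and 17 (C12=C12').** The central bond is cut as an alkene made by sulfone olefination. This cut divides the molecule into two bicycles of equal size that differ only at C10 and in the C3 protecting group. Each partner carries its reacting carbon on C11, so no stereocentre is touched. The forward reaction only has to join two hindered partners; alkene geometry is irrelevant.

**17 to 13 and 33 to 28 (functional-group adjustment).** The C12 oxygen of each half is unmasked late and becomes the aldehyde (17) or the sulfone (33). The C3 carbinol comes from the C3 ketone of oxepanones 13 and 28 by reagent-controlled hydride reduction. The ketone is flanked by a fully substituted carbon and a methylene, the pattern that oxazaborolidine catalysts read best.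

**13 to 12 and 28 to 27 (ring expansion).** Reconnecting C4' to C7' turns the oxepan-3-one into a cyclobutane fused to a 2,2-dimethyl-dihydrofuranone. In the forward sense the C3' ketyl cleaves that bond, because it joins the carbon alpha to the ketone with the carbon carrying the ring oxygen. The five-membered heterocycle becomes the seven-membered one and C7' is left ready to take up hydrogen. The gain is that the ether bridge C7'–O1'–C2' never has to be closed as a medium ring.

**12 to 11 and 27 to 26 (key disconnection).** Cutting C4'–C5' and C6'–C7' of the cyclobutane opens ring B' as well. What remains is a 3(2H)-furanone carrying at C7' a four-atom chain (C8'–C11') that ends in an isopropenyl group. The forward intramolecular [2+2] photocycloaddition must close ring B' in the straight sense and must place the C6' methyl cis to C12'. The stereocentres C10' and C11' are already in the chain and steer it.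

**11 to 6 and 8 (furanone).** The furanone is cut at O1'–C7' (cyclodehydration) and C4'–C7' (aldol, then oxidation) into aldehyde 6 and the silylated hydroxy ketone 8. A lactone bridging O–C10' and C7' would be a more direct acyl donor. Opening it, however, would free the C10' hydroxyl next to the new 1,3-diketone, where it competes with the C2' hydroxyl for C7'. An open-chain aldehyde with O–C10' silylated avoids this.

**6 back to nerol 1, and 23 back to geraniol 18 (the C10/C11 pair).** The C6'–C11' bond is cut next to the tertiary carbinol, giving a 2,3-epoxy alcohol and an isopropenyl nucleophile. Anti opening at the less substituted epoxide carbon sets C11' with inversion and leaves C10' as set by the epoxidation. The Z alcohol 1 and the E alcohol 18, epoxidised with the same tartrate, deliver the two C10 epimers that the two halves need. Allylating a methyl ketone could not do this, since it would have to distinguish a methyl from a primary alkyl group. The distal trisubstituted alkene of 1 and 18 serves as the latent C7' aldehyde.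

## Alternatives that were turned down

**Alternative 1:** Ring A is opened at C3=C4 and the C2–O1 ether is traced back to a C7 carbinol obtained by desymmetrising a prochiral cyclic 1,3-diketone. In the forward key step the second-generation Grubbs catalyst closes diene A2 to the trans-fused oxepene A1.

- For it: ring-closing metathesis to seven-membered ethers is dependable and thermal, and the trans ring fusion is fixed in an isolable precursor before the ring forms. On predictability of the key step it is stronger than a photocycloaddition.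
- Against it: the tertiary allylic ether must be made on a neopentyl-type secondary alcohol. The C3 oxygen must then be placed next to the quaternary C2 on an alkene whose less hindered end is C4. Decisively, ring B arrives as a bare cyclohexanone. C10 (methyl and oxygen) and C11 (the C12 branch) must be built on the ring afterwards, and this must be done twice with opposite sense at C10, once with and once against the bias of the same bicycle.
- Comparison: the chosen route sets C10 and C11 in open chains by reagent control (E or Z epoxide) and uses them to steer the ring closure. A1 is reached quickly but lies much further from 37 than 13 does.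

**Alternative 2:** The C6'–C11' bond is cut. In the forward key step Cp2TiCl (trivalent titanium) opens a C6'–C7' epoxide homolytically and the tertiary C6' radical closes 6-exo onto a vinyl sulfone to give A3.

- For it: the radical chemistry is reliable, polarity-matched and scalable. The sulfone for the union is delivered at C12' for free, and a tertiary carbinol from the chiral pool could serve both C10 series. On operational reliability and on delivering the coupling handle it is stronger than the chosen route.
- Against it: the C6' radical is planar and carries two groups of similar size (methyl and a CH2CH2 chain), so the quaternary centre rests on a small axial/equatorial preference. C7' needs an enantioselective epoxidation of an unfunctionalised alkene. Ring A' still has to be closed as a seven-membered ether between a hindered secondary oxygen and a tertiary carbon, in competition with six-membered closure.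
- Comparison: the chosen strategy controls C6' by allylic strain, where the two groups on the alkene carbon differ clearly (a methyl and the methylene that becomes ring A'). It also has the C7'–O1'–C2' linkage in place from a simple cyclodehydration, so the medium-ring ether closure disappears.

**Alternative 3:** The two one-carbon branches C5' and C12' are removed together and traced to the two carbons of vinylene carbonate A6 added across the C6'=C11' bond of enone A5. The forward key step is an intermolecular [2+2] photocycloaddition giving the cis-fused cyclobutane carbonate A4, whose diol is later cleaved to two formyl groups.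

- For it: ring B' exists beforehand, so there is no straight-versus-crossed question and the cyclobutane stereochemistry is easier to foresee. The quaternary C6' and both branches come in one step. On these points it is at least as strong as the chosen route.
- Against it: the reaction is intermolecular (excess A6, enone dimerisation), and the face selectivity against the C10' substituents would have to hold for both C10 epimers. After cleavage the two aldehydes must be differentiated and C11' epimerised next to a beta oxygen. The whole of ring A' (C4', C3', C2', the ether bridge, the C3' carbinol and a stereoselective reduction at C7') remains to be built.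
- Comparison: both routes carry a photochemical risk. A4 buys only two bonds to one-carbon stubs, whereas 12 contains ring B' and every atom of ring A'.

Key step: step 8

## Route

Abbreviations: TBS = tert-butyldimethylsilyl, TMS = trimethylsilyl, Bn = benzyl, PT = 1-phenyl-1H-tetrazol-5-yl, DMP = Dess–Martin periodinane.

Remark: the transient epoxides 5 and 22 and the aldol adducts 9 and 24 are epimer mixtures at a carbon that loses its stereogenicity one operation later; their SMILES leave that centre open.

Remark: the epoxy alcohols 2 and 19 are expected in high but not perfect enantiomeric excess; because both halves are made in the same enantiomeric series, minor-series material ends after step 27 as a diastereomer of 34 and is removed there.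

Remark: alkene 34 is written as the expected E isomer; any Z isomer converges in step 30.

Step 1
Reactants: 1 nerol
Product: 2 [(2S,3R)-3-methyl-3-(4-methylpent-3-en-1-yl)oxiran-2-yl]methanol
Conditions: Ti(OiPr)4 (10 mol %), L-(+)-diethyl tartrate (12 mol %), t-BuOOH, 4 Å molecular sieves, CH2Cl2, −20 °C
Reagents that add atoms: tert-butyl hydroperoxide, CC(C)(C)OO
Why: Sharpless asymmetric epoxidation; the allylic hydroxyl binds titanium, so only the 2,3-alkene reacts, and the L-(+)-tartrate complex delivers oxygen to the face that gives the (2S,3R) epoxide of the Z alcohol. This fixes C10' (epoxide C3) and places the C11' oxygen for later inversion.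

Step 2
Reactants: 2 (2S,3R)-2,3-epoxynerol
Product: 3 (2R,3R)-3,7-dimethyl-2-(prop-1-en-2-yl)oct-6-ene-1,3-diol
Conditions: CH2=C(CH3)MgBr (4 equiv), CuI (20 mol %), THF, −30 → 0 °C
Reagents that add atoms: isopropenylmagnesium bromide, CC(=C)[Mg]Br
Why: Copper-catalysed Grignard opening of a 2,3-epoxy alcohol; the organocopper attacks anti at C2 because C3 is fully substituted, giving the 1,3-diol. Inversion at C2 sets C11', the tertiary carbinol keeps the C10' configuration, and the C6'–C11' bond is formed.

Step 3
Reactants: 3 (2R,3R)-diol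
Product: 4 (2R,3R)-1,3-bis(TBS-oxy)-3,7-dimethyl-2-(prop-1-en-2-yl)oct-6-ene
Conditions: TBSOTf (3 equiv), 2,6-lutidine, CH2Cl2, 0 °C → rt
Reagents that add atoms: tert-butyldimethylsilyl trifluoromethanesulfonate, CC(C)(C)[Si](C)(C)OS(=O)(=O)C(F)(F)F
Why: Silyl triflate with a hindered pyridine base silylates the primary and the tertiary hydroxyl in one operation. The tertiary ether is essential: a free C10' hydroxyl would add to C7' once that carbon is a ketone (hemiketal, alkylidene tetrahydrofuran or spiroketal in place of the furanone).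

Step 4
Reactants: 4 bis-silyl ether
Product: 6 (4R,5R)-4-(TBS-oxy)-5-[(TBS-oxy)methyl]-4,6-dimethylhept-6-enal, via epoxide 5 (not isolated)
Conditions: mCPBA (1.0 equiv), CH2Cl2, −10 °C; then H5IO6, THF/H2O, 0 °C
Reagents that add atoms: meta-chloroperoxybenzoic acid, OOC(=O)c1cccc(Cl)c1
Why: Electrophilic epoxidation favours the electron-rich, unhindered trisubstituted alkene over the 1,1-disubstituted one, which is shielded by the two silylated stereocentres. Periodic acid then hydrolyses and cleaves the epoxide in the same flask to the C7' aldehyde and acetone.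

Step 5
Reactants: 7 3-hydroxy-3-methylbutan-2-one
Product: 8 3-methyl-3-(TMS-oxy)butan-2-one
Conditions: TMSCl, Et3N, DMAP (cat.), CH2Cl2, 0 °C → rt
Reagents that add atoms: chlorotrimethylsilane, C[Si](C)(C)Cl
Why: Standard silylation of a tertiary alcohol; the ether lets the ketone form a single lithium enolate at its methyl group and is removed by mild acid in step 7.

Step 6
Reactants: 6 aldehyde; 8 silyloxy ketone
Product: 9 (8R,9R)-8-(TBS-oxy)-9-[(TBS-oxy)methyl]-5-hydroxy-2,8,10-trimethyl-2-(TMS-oxy)undec-10-en-3-one (both C5 epimers)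
Conditions: 8, LiN(iPr)2, THF, −78 °C; then 6, −78 °C
Reagents that add atoms: none
Why: Lithium enolate aldol addition; the only enolisable position of 8 is its methyl group, which becomes C4' and bonds to C7'. The new carbinol centre is uncontrolled and is oxidised in the next step.

Step 7
Reactants: 9 aldol adduct
Product: 11 5-[(3R,4R)-3-(TBS-oxy)-4-[(TBS-oxy)methyl]-3,5-dimethylhex-5-en-1-yl]-2,2-dimethylfuran-3(2H)-one, via diketone 10 (not isolated)
Conditions: DMP (1.3 equiv), wet CH2Cl2, 0 °C → rt; then TsOH·H2O (0.2 equiv), rt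
Reagents that add atoms: none
Why: Dess–Martin oxidation of the beta-hydroxy ketone gives the 1,3-diketone; acid removes the labile tertiary TMS ether, the freed hydroxyl adds 5-exo to the C7' carbonyl and the hemiketal dehydrates to the vinylogous ester (classical 3(2H)-furanone synthesis by aldol, oxidation and cyclodehydration). The primary and tertiary TBS ethers tolerate brief catalytic acid in CH2Cl2.

Step 8
Reactants: 11 furanone
Product: 12 (1R,5R,7S,8R,9R)-9-(TBS-oxy)-8-[(TBS-oxy)methyl]-3,3,7,9-tetramethyl-2-oxatricyclo[5.4.0.0(1,5)]undecan-4-one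
Conditions: hν (λ ≥ 300 nm, Pyrex filter), degassed MeCN, 0.005 M, rt
Reagents that add atoms: none
Why: Excitation of the vinylogous ester (n→π*, then intersystem crossing) gives the furanone triplet, which adds to the tethered 1,1-disubstituted alkene stepwise through a 1,4-biradical; this is the intramolecular enone–alkene [2+2] photocycloaddition known for 3(2H)-furanones and other beta-alkoxy enones with alkenyl chains. Ring B' closes in the straight (1,6) mode, C7' bonding to C6' through the four-atom tether C8'–C11' in a chair-like array, and the cyclobutane closes by biradical collapse between C4' and C5', cis-fused to ring B' and necessarily cis-fused to the furanone ring. C6' is controlled by C11': allylic strain holds the C11'–H bond in the plane of the C6'=C5' bond, eclipsing the methylene, so C12' lies pseudo-equatorial and the furanone, which hangs on the C10' branch, can only reach the alkene face that leaves the C6' methyl anti to C11'–H, that is cis to C12'. C7' follows from C6' because the second bond forms on the same face, and C4' is fixed by the cis fusion of the five- and four-membered rings. The step needs straight rather than crossed regiochemistry and the face selectivity just described. The first is secured by the tether: crossed closure would need a seven-membered first ring and would give a strained bridged adduct, while biradicals that cannot close revert to 11. The second is secured by the C11' stereocentre, helped by the quaternary C10' centre, which folds the tether (Thorpe–Ingold effect); the C10' silyl ether ends up axial and is a spectator.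

Step 9
Reactants: 12 photoadduct
Product: 13 (5aS,6R,7R,9aS)-7-(TBS-oxy)-6-[(TBS-oxy)methyl]-2,2,5a,7-tetramethyloctahydro-1-benzoxepin-3(2H)-one
Conditions: SmI2 (3 equiv), HMPA, t-BuOH, THF, −78 → 0 °C
Reagents that add atoms: none
Why: Ketyl fragmentation of a cyclobutyl ketone by divalent samarium; cleavage of C4'–C7' releases a tertiary alpha-alkoxy radical and turns the strained 2-oxabicyclo[3.2.0]heptanone into the samarium enolate of the oxepanone. The C7' centre is reduced and protonated from the axial direction, anti to the axial C6' methyl, which gives C7'–H trans to that methyl (the trans ring fusion).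

Step 10
Reactants: 13 oxepanone
Product: 14 (3S,5aS,6R,7R,9aS)-7-(TBS-oxy)-6-[(TBS-oxy)methyl]-2,2,5a,7-tetramethyldecahydro-1-benzoxepin-3-ol
Conditions: (R)-1-methyl-3,3-diphenyltetrahydro-1H,3H-pyrrolo[1,2-c][1,3,2]oxazaborole (0.3 equiv), BH3·SMe2, THF, −20 °C
Reagents that add atoms: none
Why: Corey–Bakshi–Shibata reduction; the fully substituted C2' acts as the large and the C4' methylene as the small group, so the (R)-catalyst gives the (3S)-alcohol in the sense in which acetophenone gives (S)-1-phenylethanol. Reagent control is chosen because the intrinsic face bias of the oxepanone is uncertain; NaBH4 and LiBH(s-Bu)3 remain as the two substrate-controlled options.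

Step 11
Reactants: 14 alcohol
Product: 15 (3S,5aS,6R,7R,9aS)-3-(benzyloxy)-7-(TBS-oxy)-6-[(TBS-oxy)methyl]-2,2,5a,7-tetramethyldecahydro-1-benzoxepine
Conditions: NaH, BnBr, Bu4NI (cat.), THF/DMF, 0 → 40 °C
Reagents that add atoms: benzyl bromide, BrCc1ccccc1
Why: Williamson etherification of the hindered secondary alkoxide. The benzyl ether marks C3' as the one oxygen that must end free; it survives base, fluoride and acylation and leaves in the final hydrogenation.

Step 12
Reactants: 15 benzyl ether
Product: 16 [(3S,5aS,6R,7R,9aS)-3-(benzyloxy)-7-(TBS-oxy)-2,2,5a,7-tetramethyldecahydro-1-benzoxepin-6-yl]methanol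
Conditions: HF·pyridine, pyridine, THF, 0 °C → rt
Reagents that add atoms: none
Why: Selective desilylation; buffered HF·pyridine cleaves the unhindered primary silyl ether much faster than the tertiary one on C10'.

Step 13
Reactants: 16 primary alcohol
Product: 17 (3S,5aS,6S,7R,9aS)-3-(benzyloxy)-7-(TBS-oxy)-2,2,5a,7-tetramethyldecahydro-1-benzoxepine-6-carbaldehyde
Conditions: DMP, CH2Cl2, 0 °C → rt
Reagents that add atoms: none
Why: Dess–Martin oxidation under non-basic conditions, which keeps the beta-silyloxy aldehyde from eliminating. The formyl group is equatorial, so C11' has no drive to epimerise.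

Step 14
Reactants: 18 geraniol
Product: 19 [(2S,3S)-3-methyl-3-(4-methylpent-3-en-1-yl)oxiran-2-yl]methanol
Conditions: Ti(OiPr)4 (10 mol %), L-(+)-diethyl tartrate (12 mol %), t-BuOOH, 4 Å molecular sieves, CH2Cl2, −20 °C
Reagents that add atoms: tert-butyl hydroperoxide, CC(C)(C)OO
Why: Sharpless asymmetric epoxidation as in step 1; the same tartrate attacks the same face at C2, and the E geometry places the C3 methyl and chain the other way round. C10 is thereby set epimeric to C10' of the other half.

Step 15
Reactants: 19 (2S,3S)-2,3-epoxygeraniol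
Product: 20 (2R,3S)-3,7-dimethyl-2-(prop-1-en-2-yl)oct-6-ene-1,3-diol
Conditions: CH2=C(CH3)MgBr (4 equiv), CuI (20 mol %), THF, −30 → 0 °C
Reagents that add atoms: isopropenylmagnesium bromide, CC(=C)[Mg]Br
Why: Copper-catalysed anti opening at C2 of the epoxy alcohol, as in step 2; inversion at C2 gives C11 with the same sense as C11', while C10 keeps the configuration set in step 14.

Step 16
Reactants: 20 (2R,3S)-diol
Product: 21 (2R,3S)-1,3-bis(TBS-oxy)-3,7-dimethyl-2-(prop-1-en-2-yl)oct-6-ene
Conditions: TBSOTf (3 equiv), 2,6-lutidine, CH2Cl2, 0 °C → rt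
Reagents that add atoms: tert-butyldimethylsilyl trifluoromethanesulfonate, CC(C)(C)[Si](C)(C)OS(=O)(=O)C(F)(F)F
Why: Double silylation with silyl triflate, for the same reasons as in step 3.

Step 17
Reactants: 21 bis-silyl ether
Product: 23 (4S,5R)-4-(TBS-oxy)-5-[(TBS-oxy)methyl]-4,6-dimethylhept-6-enal, via epoxide 22 (not isolated)
Conditions: mCPBA (1.0 equiv), CH2Cl2, −10 °C; then H5IO6, THF/H2O, 0 °C
Reagents that add atoms: meta-chloroperoxybenzoic acid, OOC(=O)c1cccc(Cl)c1
Why: Chemoselective peracid epoxidation of the remote trisubstituted alkene followed by periodic acid cleavage, as in step 4.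

Step 18
Reactants: 23 aldehyde; 8 silyloxy ketone
Product: 24 (8S,9R)-8-(TBS-oxy)-9-[(TBS-oxy)methyl]-5-hydroxy-2,8,10-trimethyl-2-(TMS-oxy)undec-10-en-3-one (both C5 epimers)
Conditions: 8, LiN(iPr)2, THF, −78 °C; then 23, −78 °C
Reagents that add atoms: none
Why: Lithium enolate aldol addition forming C4–C7, as in step 6.

Step 19
Reactants: 24 aldol adduct
Product: 26 5-[(3S,4R)-3-(TBS-oxy)-4-[(TBS-oxy)methyl]-3,5-dimethylhex-5-en-1-yl]-2,2-dimethylfuran-3(2H)-one, via diketone 25 (not isolated)
Conditions: DMP (1.3 equiv), wet CH2Cl2, 0 °C → rt; then TsOH·H2O (0.2 equiv), rt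
Reagents that add atoms: none
Why: Dess–Martin oxidation to the 1,3-diketone, then acid-induced desilylation and cyclodehydration to the furanone, as in step 7.

Step 20
Reactants: 26 furanone
Product: 27 (1R,5R,7S,8R,9S)-9-(TBS-oxy)-8-[(TBS-oxy)methyl]-3,3,7,9-tetramethyl-2-oxatricyclo[5.4.0.0(1,5)]undecan-4-one
Conditions: hν (λ ≥ 300 nm, Pyrex filter), degassed MeCN, 0.005 M, rt
Reagents that add atoms: none
Why: The same intramolecular [2+2] photocycloaddition as in step 8; C11 again holds its hydrogen in the alkene plane and directs the C6 methyl cis to C12, with C7 and C4 following from the cis ring fusions. In this series the C10 methyl becomes axial and meets the C6 methyl 1,3-diaxially, so the closure is expected to be slower, but the element that controls the face is unchanged.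

Step 21
Reactants: 27 photoadduct
Product: 28 (5aS,6R,7S,9aS)-7-(TBS-oxy)-6-[(TBS-oxy)methyl]-2,2,5a,7-tetramethyloctahydro-1-benzoxepin-3(2H)-one
Conditions: SmI2 (3 equiv), HMPA, t-BuOH, THF, −78 → 0 °C
Reagents that add atoms: none
Why: Ketyl fragmentation of the C4–C7 bond and axial hydrogen delivery to C7 anti to the C6 methyl, as in step 9.

Step 22
Reactants: 28 oxepanone
Product: 29 (3S,5aS,6R,7S,9aS)-7-(TBS-oxy)-6-[(TBS-oxy)methyl]-2,2,5a,7-tetramethyldecahydro-1-benzoxepin-3-ol
Conditions: (R)-1-methyl-3,3-diphenyltetrahydro-1H,3H-pyrrolo[1,2-c][1,3,2]oxazaborole (0.3 equiv), BH3·SMe2, THF, −20 °C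
Reagents that add atoms: none
Why: Corey–Bakshi–Shibata reduction with C2 as the large and C4 as the small group, giving the (3S)-alcohol as in step 10.

Step 23
Reactants: 29 alcohol
Product: 30 (3S,5aS,6R,7S,9aS)-3,7-bis(TBS-oxy)-6-[(TBS-oxy)methyl]-2,2,5a,7-tetramethyldecahydro-1-benzoxepine
Conditions: TBSOTf, 2,6-lutidine, CH2Cl2, 0 °C → rt
Reagents that add atoms: tert-butyldimethylsilyl trifluoromethanesulfonate, CC(C)(C)[Si](C)(C)OS(=O)(=O)C(F)(F)F
Why: Silyl triflate silylates the hindered secondary C3 hydroxyl. A silyl ether is used here because this oxygen is to be freed together with the tertiary ones and acetylated at the end.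

Step 24
Reactants: 30 tris-silyl ether
Product: 31 [(3S,5aS,6R,7S,9aS)-3,7-bis(TBS-oxy)-2,2,5a,7-tetramethyldecahydro-1-benzoxepin-6-yl]methanol
Conditions: HF·pyridine, pyridine, THF, 0 °C → rt
Reagents that add atoms: none
Why: Selective desilylation; the primary silyl ether is cleaved far faster than the tertiary one and the neopentyl-type secondary one.

Step 25
Reactants: 31 primary alcohol
Product: 32 5-({[(3S,5aS,6S,7S,9aS)-3,7-bis(TBS-oxy)-2,2,5a,7-tetramethyldecahydro-1-benzoxepin-6-yl]methyl}sulfanyl)-1-phenyl-1H-tetrazole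
Conditions: 1-phenyl-1H-tetrazole-5-thiol, PPh3, diisopropyl azodicarboxylate, THF, 0 °C → rt
Reagents that add atoms: 1-phenyl-1H-tetrazole-5-thiol, Sc1nnnn1-c1ccccc1
Why: Mitsunobu thioetherification; the acidic thiol displaces the phosphonium-activated primary oxygen. No other free hydroxyl is present.

Step 26
Reactants: 32 sulfide
Product: 33 5-({[(3S,5aS,6S,7S,9aS)-3,7-bis(TBS-oxy)-2,2,5a,7-tetramethyldecahydro-1-benzoxepin-6-yl]methyl}sulfonyl)-1-phenyl-1H-tetrazole
Conditions: (NH4)6Mo7O24·4H2O (20 mol %), 30% aq. H2O2, EtOH, 0 °C → rt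
Reagents that add atoms: hydrogen peroxide, OO
Why: Molybdate-catalysed peroxide oxidation of the sulfide to the sulfone, the usual entry to tetrazolyl sulfones; silyl ethers and the ring ether are inert.

Step 27
Reactants: 33 PT sulfone; 17 aldehyde
Product: 34 (E)-1-[(3S,5aS,6S,7S,9aS)-3,7-bis(TBS-oxy)-2,2,5a,7-tetramethyldecahydro-1-benzoxepin-6-yl]-2-[(3S,5aS,6S,7R,9aS)-3-(benzyloxy)-7-(TBS-oxy)-2,2,5a,7-tetramethyldecahydro-1-benzoxepin-6-yl]ethene
Conditions: 33, KN(SiMe3)2, DME, −78 °C; then 17, −78 °C → rt
Reagents that add atoms: none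
Why: Julia–Kocienski olefination; the sulfonyl carbanion adds to the aldehyde, the alkoxide attacks the tetrazole (Smiles rearrangement), and loss of SO2 and the tetrazolone gives the alkene directly. Both tertiary oxygens are silyl ethers, so neither beta-elimination in 17 nor acyl transfer to the carbanion of 33 can occur; alkene geometry is of no consequence.

Step 28
Reactants: 34 alkene
Product: 35 (3S,5aS,6S,7S,9aS)-6-[(E)-2-{(3S,5aS,6S,7R,9aS)-3-(benzyloxy)-7-hydroxy-2,2,5a,7-tetramethyldecahydro-1-benzoxepin-6-yl}ethenyl]-2,2,5a,7-tetramethyldecahydro-1-benzoxepine-3,7-diol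
Conditions: Bu4NF (excess), THF, 60 °C
Reagents that add atoms: none
Why: Fluoride-induced desilylation; heating is needed for the two tertiary ethers and the hindered secondary one. The benzyl ether and the alkene are untouched.

Step 29
Reactants: 35 triol
Product: 36 (3S,5aS,6S,7S,9aS)-6-[(E)-2-{(3S,5aS,6S,7R,9aS)-7-acetoxy-3-(benzyloxy)-2,2,5a,7-tetramethyldecahydro-1-benzoxepin-6-yl}ethenyl]-2,2,5a,7-tetramethyldecahydro-1-benzoxepine-3,7-diyl diacetate
Conditions: n-BuLi (3.3 equiv), THF, −78 °C; then Ac2O (excess), −78 °C → rt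
Reagents that add atoms: acetic anhydride, CC(=O)OC(C)=O
Why: Acylation of preformed lithium alkoxides, the method of choice for hindered tertiary alcohols that react sluggishly as neutral hydroxyls; the secondary C3 alkoxide is acetylated as well. C3' is a benzyl ether and stays unacylated.

Step 30
Reactants: 36 triacetate
Product: 37 CNP0169816.2, (3S,5aS,6S,7S,9aS)-6-{2-[(3S,5aS,6S,7R,9aS)-7-acetoxy-3-hydroxy-2,2,5a,7-tetramethyldecahydro-1-benzoxepin-6-yl]ethyl}-2,2,5a,7-tetramethyldecahydro-1-benzoxepine-3,7-diyl diacetate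
Conditions: H2 (1–3 atm), Pd/C (10% palladium on carbon), EtOAc/EtOH, rt
Reagents that add atoms: none
Why: Heterogeneous hydrogenation saturates the 1,2-disubstituted alkene and hydrogenolyses the benzyl ether in one operation. The acetates are neither allylic nor benzylic and survive, and no stereocentre is formed.

## Compound list

1 | nerol, (2Z)-3,7-dimethylocta-2,6-dien-1-ol | OC/C=C(C)\CCC=C(C)C | starting material
2 | [(2S,3R)-3-methyl-3-(4-methylpent-3-en-1-yl)oxiran-2-yl]methanol | OC[C@@H]1O[C@]1(C)CCC=C(C)C | intermediate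
3 | (2R,3R)-3,7-dimethyl-2-(prop-1-en-2-yl)oct-6-ene-1,3-diol | CC(C)=CCC[C@@](C)(O)[C@@H](CO)C(C)=C | intermediate
4 | (2R,3R)-1,3-bis[(tert-butyldimethylsilyl)oxy]-3,7-dimethyl-2-(prop-1-en-2-yl)oct-6-ene | CC(C)=CCC[C@@](C)(O[Si](C)(C)C(C)(C)C)[C@@H](CO[Si](C)(C)C(C)(C)C)C(C)=C | intermediate
5 | 3-[(3R,4R)-3-[(tert-butyldimethylsilyl)oxy]-4-{[(tert-butyldimethylsilyl)oxy]methyl}-3,5-dimethylhex-5-en-1-yl]-2,2-dimethyloxirane (both epimers at the oxirane CH) | CC1(C)OC1CC[C@@](C)(O[Si](C)(C)C(C)(C)C)[C@@H](CO[Si](C)(C)C(C)(C)C)C(C)=C | intermediate (not isolated)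
6 | (4R,5R)-4-[(tert-butyldimethylsilyl)oxy]-5-{[(tert-butyldimethylsilyl)oxy]methyl}-4,6-dimethylhept-6-enal | O=CCC[C@@](C)(O[Si](C)(C)C(C)(C)C)[C@@H](CO[Si](C)(C)C(C)(C)C)C(C)=C | intermediate
7 | 3-hydroxy-3-methylbutan-2-one | CC(=O)C(C)(C)O | starting material
8 | 3-methyl-3-[(trimethylsilyl)oxy]butan-2-one | CC(=O)C(C)(C)O[Si](C)(C)C | intermediate
9 | (8R,9R)-8-[(tert-butyldimethylsilyl)oxy]-9-{[(tert-butyldimethylsilyl)oxy]methyl}-5-hydroxy-2,8,10-trimethyl-2-[(trimethylsilyl)oxy]undec-10-en-3-one (both C5 epimers) | CC(C)(O[Si](C)(C)C)C(=O)CC(O)CC[C@@](C)(O[Si](C)(C)C(C)(C)C)[C@@H](CO[Si](C)(C)C(C)(C)C)C(C)=C | intermediate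
10 | (8R,9R)-8-[(tert-butyldimethylsilyl)oxy]-9-{[(tert-butyldimethylsilyl)oxy]methyl}-2,8,10-trimethyl-2-[(trimethylsilyl)oxy]undec-10-ene-3,5-dione | CC(C)(O[Si](C)(C)C)C(=O)CC(=O)CC[C@@](C)(O[Si](C)(C)C(C)(C)C)[C@@H](CO[Si](C)(C)C(C)(C)C)C(C)=C | intermediate (not isolated)
11 | 5-[(3R,4R)-3-[(tert-butyldimethylsilyl)oxy]-4-{[(tert-butyldimethylsilyl)oxy]methyl}-3,5-dimethylhex-5-en-1-yl]-2,2-dimethylfuran-3(2H)-one | CC1(C)OC(=CC1=O)CC[C@@](C)(O[Si](C)(C)C(C)(C)C)[C@@H](CO[Si](C)(C)C(C)(C)C)C(C)=C | intermediate
12 | (1R,5R,7S,8R,9R)-9-[(tert-butyldimethylsilyl)oxy]-8-{[(tert-butyldimethylsilyl)oxy]methyl}-3,3,7,9-tetramethyl-2-oxatricyclo[5.4.0.0(1,5)]undecan-4-one | CC1(C)O[C@@]23CC[C@@](C)(O[Si](C)(C)C(C)(C)C)[C@@H](CO[Si](C)(C)C(C)(C)C)[C@]2(C)C[C@H]3C1=O | intermediate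
13 | (5aS,6R,7R,9aS)-7-[(tert-butyldimethylsilyl)oxy]-6-{[(tert-butyldimethylsilyl)oxy]methyl}-2,2,5a,7-tetramethyloctahydro-1-benzoxepin-3(2H)-one | CC(C)(C)[Si](C)(C)OC[C@H]1[C@]2(C)CCC(=O)C(C)(C)O[C@H]2CC[C@@]1(C)O[Si](C)(C)C(C)(C)C | intermediate
14 | (3S,5aS,6R,7R,9aS)-7-[(tert-butyldimethylsilyl)oxy]-6-{[(tert-butyldimethylsilyl)oxy]methyl}-2,2,5a,7-tetramethyldecahydro-1-benzoxepin-3-ol | CC(C)(C)[Si](C)(C)OC[C@H]1[C@]2(C)CC[C@H](O)C(C)(C)O[C@H]2CC[C@@]1(C)O[Si](C)(C)C(C)(C)C | intermediate
15 | (3S,5aS,6R,7R,9aS)-3-(benzyloxy)-7-[(tert-butyldimethylsilyl)oxy]-6-{[(tert-butyldimethylsilyl)oxy]methyl}-2,2,5a,7-tetramethyldecahydro-1-benzoxepine | CC(C)(C)[Si](C)(C)OC[C@H]1[C@]2(C)CC[C@H](OCc3ccccc3)C(C)(C)O[C@H]2CC[C@@]1(C)O[Si](C)(C)C(C)(C)C | intermediate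
16 | [(3S,5aS,6R,7R,9aS)-3-(benzyloxy)-7-[(tert-butyldimethylsilyl)oxy]-2,2,5a,7-tetramethyldecahydro-1-benzoxepin-6-yl]methanol | OC[C@H]1[C@]2(C)CC[C@H](OCc3ccccc3)C(C)(C)O[C@H]2CC[C@@]1(C)O[Si](C)(C)C(C)(C)C | intermediate
17 | (3S,5aS,6S,7R,9aS)-3-(benzyloxy)-7-[(tert-butyldimethylsilyl)oxy]-2,2,5a,7-tetramethyldecahydro-1-benzoxepine-6-carbaldehyde | O=C[C@H]1[C@]2(C)CC[C@H](OCc3ccccc3)C(C)(C)O[C@H]2CC[C@@]1(C)O[Si](C)(C)C(C)(C)C | intermediate
18 | geraniol, (2E)-3,7-dimethylocta-2,6-dien-1-ol | OC/C=C(C)/CCC=C(C)C | starting material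
19 | [(2S,3S)-3-methyl-3-(4-methylpent-3-en-1-yl)oxiran-2-yl]methanol | OC[C@@H]1O[C@@]1(C)CCC=C(C)C | intermediate
20 | (2R,3S)-3,7-dimethyl-2-(prop-1-en-2-yl)oct-6-ene-1,3-diol | CC(C)=CCC[C@](C)(O)[C@@H](CO)C(C)=C | intermediate
21 | (2R,3S)-1,3-bis[(tert-butyldimethylsilyl)oxy]-3,7-dimethyl-2-(prop-1-en-2-yl)oct-6-ene | CC(C)=CCC[C@](C)(O[Si](C)(C)C(C)(C)C)[C@@H](CO[Si](C)(C)C(C)(C)C)C(C)=C | intermediate
22 | 3-[(3S,4R)-3-[(tert-butyldimethylsilyl)oxy]-4-{[(tert-butyldimethylsilyl)oxy]methyl}-3,5-dimethylhex-5-en-1-yl]-2,2-dimethyloxirane (both epimers at the oxirane CH) | CC1(C)OC1CC[C@](C)(O[Si](C)(C)C(C)(C)C)[C@@H](CO[Si](C)(C)C(C)(C)C)C(C)=C | intermediate (not isolated)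
23 | (4S,5R)-4-[(tert-butyldimethylsilyl)oxy]-5-{[(tert-butyldimethylsilyl)oxy]methyl}-4,6-dimethylhept-6-enal | O=CCC[C@](C)(O[Si](C)(C)C(C)(C)C)[C@@H](CO[Si](C)(C)C(C)(C)C)C(C)=C | intermediate
24 | (8S,9R)-8-[(tert-butyldimethylsilyl)oxy]-9-{[(tert-butyldimethylsilyl)oxy]methyl}-5-hydroxy-2,8,10-trimethyl-2-[(trimethylsilyl)oxy]undec-10-en-3-one (both C5 epimers) | CC(C)(O[Si](C)(C)C)C(=O)CC(O)CC[C@](C)(O[Si](C)(C)C(C)(C)C)[C@@H](CO[Si](C)(C)C(C)(C)C)C(C)=C | intermediate
25 | (8S,9R)-8-[(tert-butyldimethylsilyl)oxy]-9-{[(tert-butyldimethylsilyl)oxy]methyl}-2,8,10-trimethyl-2-[(trimethylsilyl)oxy]undec-10-ene-3,5-dione | CC(C)(O[Si](C)(C)C)C(=O)CC(=O)CC[C@](C)(O[Si](C)(C)C(C)(C)C)[C@@H](CO[Si](C)(C)C(C)(C)C)C(C)=C | intermediate (not isolated)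
26 | 5-[(3S,4R)-3-[(tert-butyldimethylsilyl)oxy]-4-{[(tert-butyldimethylsilyl)oxy]methyl}-3,5-dimethylhex-5-en-1-yl]-2,2-dimethylfuran-3(2H)-one | CC1(C)OC(=CC1=O)CC[C@](C)(O[Si](C)(C)C(C)(C)C)[C@@H](CO[Si](C)(C)C(C)(C)C)C(C)=C | intermediate
27 | (1R,5R,7S,8R,9S)-9-[(tert-butyldimethylsilyl)oxy]-8-{[(tert-butyldimethylsilyl)oxy]methyl}-3,3,7,9-tetramethyl-2-oxatricyclo[5.4.0.0(1,5)]undecan-4-one | CC1(C)O[C@@]23CC[C@](C)(O[Si](C)(C)C(C)(C)C)[C@@H](CO[Si](C)(C)C(C)(C)C)[C@]2(C)C[C@H]3C1=O | intermediate
28 | (5aS,6R,7S,9aS)-7-[(tert-butyldimethylsilyl)oxy]-6-{[(tert-butyldimethylsilyl)oxy]methyl}-2,2,5a,7-tetramethyloctahydro-1-benzoxepin-3(2H)-one | CC(C)(C)[Si](C)(C)OC[C@H]1[C@]2(C)CCC(=O)C(C)(C)O[C@H]2CC[C@]1(C)O[Si](C)(C)C(C)(C)C | intermediate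
29 | (3S,5aS,6R,7S,9aS)-7-[(tert-butyldimethylsilyl)oxy]-6-{[(tert-butyldimethylsilyl)oxy]methyl}-2,2,5a,7-tetramethyldecahydro-1-benzoxepin-3-ol | CC(C)(C)[Si](C)(C)OC[C@H]1[C@]2(C)CC[C@H](O)C(C)(C)O[C@H]2CC[C@]1(C)O[Si](C)(C)C(C)(C)C | intermediate
30 | (3S,5aS,6R,7S,9aS)-3,7-bis[(tert-butyldimethylsilyl)oxy]-6-{[(tert-butyldimethylsilyl)oxy]methyl}-2,2,5a,7-tetramethyldecahydro-1-benzoxepine | CC(C)(C)[Si](C)(C)OC[C@H]1[C@]2(C)CC[C@H](O[Si](C)(C)C(C)(C)C)C(C)(C)O[C@H]2CC[C@]1(C)O[Si](C)(C)C(C)(C)C | intermediate
31 | [(3S,5aS,6R,7S,9aS)-3,7-bis[(tert-butyldimethylsilyl)oxy]-2,2,5a,7-tetramethyldecahydro-1-benzoxepin-6-yl]methanol | OC[C@H]1[C@]2(C)CC[C@H](O[Si](C)(C)C(C)(C)C)C(C)(C)O[C@H]2CC[C@]1(C)O[Si](C)(C)C(C)(C)C | intermediate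
32 | 5-({[(3S,5aS,6S,7S,9aS)-3,7-bis[(tert-butyldimethylsilyl)oxy]-2,2,5a,7-tetramethyldecahydro-1-benzoxepin-6-yl]methyl}sulfanyl)-1-phenyl-1H-tetrazole | c1ccc(cc1)-n1nnnc1SC[C@H]1[C@]2(C)CC[C@H](O[Si](C)(C)C(C)(C)C)C(C)(C)O[C@H]2CC[C@]1(C)O[Si](C)(C)C(C)(C)C | intermediate
33 | 5-({[(3S,5aS,6S,7S,9aS)-3,7-bis[(tert-butyldimethylsilyl)oxy]-2,2,5a,7-tetramethyldecahydro-1-benzoxepin-6-yl]methyl}sulfonyl)-1-phenyl-1H-tetrazole | c1ccc(cc1)-n1nnnc1S(=O)(=O)C[C@H]1[C@]2(C)CC[C@H](O[Si](C)(C)C(C)(C)C)C(C)(C)O[C@H]2CC[C@]1(C)O[Si](C)(C)C(C)(C)C | intermediate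
34 | (E)-1-[(3S,5aS,6S,7S,9aS)-3,7-bis[(tert-butyldimethylsilyl)oxy]-2,2,5a,7-tetramethyldecahydro-1-benzoxepin-6-yl]-2-[(3S,5aS,6S,7R,9aS)-3-(benzyloxy)-7-[(tert-butyldimethylsilyl)oxy]-2,2,5a,7-tetramethyldecahydro-1-benzoxepin-6-yl]ethene | C(=C/[C@H]1[C@]2(C)CC[C@H](OCc3ccccc3)C(C)(C)O[C@H]2CC[C@@]1(C)O[Si](C)(C)C(C)(C)C)\[C@H]1[C@]2(C)CC[C@H](O[Si](C)(C)C(C)(C)C)C(C)(C)O[C@H]2CC[C@]1(C)O[Si](C)(C)C(C)(C)C | intermediate
35 | (3S,5aS,6S,7S,9aS)-6-[(E)-2-{(3S,5aS,6S,7R,9aS)-3-(benzyloxy)-7-hydroxy-2,2,5a,7-tetramethyldecahydro-1-benzoxepin-6-yl}ethenyl]-2,2,5a,7-tetramethyldecahydro-1-benzoxepine-3,7-diol | C(=C/[C@H]1[C@]2(C)CC[C@H](OCc3ccccc3)C(C)(C)O[C@H]2CC[C@@]1(C)O)\[C@H]1[C@]2(C)CC[C@H](O)C(C)(C)O[C@H]2CC[C@]1(C)O | intermediate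
36 | (3S,5aS,6S,7S,9aS)-6-[(E)-2-{(3S,5aS,6S,7R,9aS)-7-acetoxy-3-(benzyloxy)-2,2,5a,7-tetramethyldecahydro-1-benzoxepin-6-yl}ethenyl]-2,2,5a,7-tetramethyldecahydro-1-benzoxepine-3,7-diyl diacetate | C(=C/[C@H]1[C@]2(C)CC[C@H](OCc3ccccc3)C(C)(C)O[C@H]2CC[C@@]1(C)OC(C)=O)\[C@H]1[C@]2(C)CC[C@H](OC(C)=O)C(C)(C)O[C@H]2CC[C@]1(C)OC(C)=O | intermediate
37 | CNP0169816.2, (3S,5aS,6S,7S,9aS)-6-{2-[(3S,5aS,6S,7R,9aS)-7-acetoxy-3-hydroxy-2,2,5a,7-tetramethyldecahydro-1-benzoxepin-6-yl]ethyl}-2,2,5a,7-tetramethyldecahydro-1-benzoxepine-3,7-diyl diacetate | CC(=O)O[C@H]1CC[C@]2(C)[C@H](CC[C@](C)(OC(C)=O)[C@H]2CC[C@H]2[C@]3(C)CC[C@H](O)C(C)(C)O[C@H]3CC[C@@]2(C)OC(C)=O)OC1(C)C | target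

## Step count and least certain steps

Total: 30 steps. Longest linear sequence: 17 steps (steps 14–30, from geraniol 18). The nerol branch has 12 steps before the union (steps 1–4 and 6–13), and the silyl ketone 8 is a one-step side branch (step 5).

**Step 8 (key step; step 20 is the same reaction on the C10 epimer).** The most likely failure is unproductive decay of the biradical together with closure from poorly organised tether rotamers. The four-atom tether offers no five-membered first closure, the alkene carbon that must bond to C7' is fully substituted, and the two bulky silyl ethers of open-chain 11 populate rotamers in which the C9' and C6' branches are anti. The outcome would be low conversion, crossed closure or leakage to the C6' epimer. The fallback ties the two oxygens into a ring before irradiation. Both silyl groups of 11 are removed with HF·pyridine to give the furanone diol F1, which with di-tert-butylsilyl bis(trifluoromethanesulfonate) and 2,6-lutidine gives the cyclic di-tert-butylsilylene F2. In its six-membered dioxasilinane the C9' and C6' branches are cis on adjacent ring carbons and therefore always gauche, which is the arrangement the cyclisation needs, and the crowding by two separate silyl groups is gone. Irradiation as in step 8 should give the silylene-bridged photoadduct F3. HF·pyridine then frees the photoadduct diol F4, and double silylation as in step 3 returns to 12.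

**Step 9 (and step 21).** The ketyl may fragment along the wrong bond. The C4'–C5' bond, exocyclic to the five-membered ring, overlaps better with the ketyl than the ring-fusion bond C4'–C7', and the C2'–O1' bond alpha to the ketone could be expelled as alkoxide. The wanted mode is favoured by radical stability and strain release but is the least well aligned. The fallback replaces the radical by an ionic opening, for which only the C4'–C7' bond is activated: the photoadduct is a donor–acceptor cyclobutane (O1' on C7', the ketone on C4'). Treating 12 with trimethylsilyl trifluoromethanesulfonate and Et3SiH in CH2Cl2 at −78 °C should heterolyse that bond to an oxocarbenium ion at C7' and the trimethylsilyl enol ether F5. The silane reduces the cation axially, anti to the C6' methyl, and aqueous work-up hydrolyses F5 to 13.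

**Step 27.** Both partners carry the reacting carbon on a ring CH flanked by two fully substituted carbons, so addition may be slow. Proton transfer from C11'–H of 17 to the sulfonyl carbanion can then compete, followed by loss of the C10' silyloxy group, which is axial and anti-periplanar to that hydrogen. The fallback reverses the roles of the halves. Alcohol 16 is taken through the Mitsunobu and oxidation conditions of steps 25 and 26 to the PT sulfide F6 and the PT sulfone F7. Alcohol 31 is oxidised as in step 13 to the aldehyde F8, in which the C10 silyloxy group is equatorial and gauche to C11–H, an arrangement that does not support elimination. Union of F7 and F8 under the conditions of step 27 returns to 34.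

**Step 29.** Acylation of the C10' alkoxide may stay incomplete, because this oxygen is axial and 1,3-diaxial to the C6' methyl, and aggregation of a trilithium alkoxide may slow it further. The fallback is a staged acylation with electrophile instead of nucleophile activation. Ac2O with DMAP and Et3N on 35 should acetylate the secondary C3 hydroxyl and the equatorial C10 hydroxyl to give the diacetate F9, with only the axial C10' hydroxyl free. Ac2O with catalytic Sc(OTf)3 in MeCN at −20 °C then acetylates this last position and returns to 36. The low temperature is chosen to spare the benzyl ether and to avoid ionisation of the tertiary carbinol.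

## Further compounds

F1 | step 8 | 5-[(3R,4R)-3-hydroxy-4-(hydroxymethyl)-3,5-dimethylhex-5-en-1-yl]-2,2-dimethylfuran-3(2H)-one | CC1(C)OC(=CC1=O)CC[C@@](C)(O)[C@@H](CO)C(C)=C
F2 | step 8 | 5-{2-[(4R,5R)-2,2-di-tert-butyl-4-methyl-5-(prop-1-en-2-yl)-1,3,2-dioxasilinan-4-yl]ethyl}-2,2-dimethylfuran-3(2H)-one | CC1(C)OC(=CC1=O)CC[C@@]2(C)O[Si](C(C)(C)C)(C(C)(C)C)OC[C@H]2C(C)=C
F3 | step 8 | di-tert-butylsilylene derivative of (1R,5R,7S,8R,9R)-9-hydroxy-8-(hydroxymethyl)-3,3,7,9-tetramethyl-2-oxatricyclo[5.4.0.0(1,5)]undecan-4-one (silicon bridging the two oxygens) | CC1(C)O[C@@]23CC[C@@]4(C)O[Si](C(C)(C)C)(C(C)(C)C)OC[C@H]4[C@]2(C)C[C@H]3C1=O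
F4 | step 8 | (1R,5R,7S,8R,9R)-9-hydroxy-8-(hydroxymethyl)-3,3,7,9-tetramethyl-2-oxatricyclo[5.4.0.0(1,5)]undecan-4-one | CC1(C)O[C@@]23CC[C@@](C)(O)[C@@H](CO)[C@]2(C)C[C@H]3C1=O
F5 | step 9 | (5aS,6R,7R,9aS)-7-[(tert-butyldimethylsilyl)oxy]-6-{[(tert-butyldimethylsilyl)oxy]methyl}-2,2,5a,7-tetramethyl-3-[(trimethylsilyl)oxy]-2,5,5a,6,7,8,9,9a-octahydro-1-benzoxepine | CC(C)(C)[Si](C)(C)OC[C@H]1[C@]2(C)CC=C(O[Si](C)(C)C)C(C)(C)O[C@H]2CC[C@@]1(C)O[Si](C)(C)C(C)(C)C
F6 | step 27 | 5-({[(3S,5aS,6S,7R,9aS)-3-(benzyloxy)-7-[(tert-butyldimethylsilyl)oxy]-2,2,5a,7-tetramethyldecahydro-1-benzoxepin-6-yl]methyl}sulfanyl)-1-phenyl-1H-tetrazole | c1ccc(cc1)-n1nnnc1SC[C@H]1[C@]2(C)CC[C@H](OCc3ccccc3)C(C)(C)O[C@H]2CC[C@@]1(C)O[Si](C)(C)C(C)(C)C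
F7 | step 27 | 5-({[(3S,5aS,6S,7R,9aS)-3-(benzyloxy)-7-[(tert-butyldimethylsilyl)oxy]-2,2,5a,7-tetramethyldecahydro-1-benzoxepin-6-yl]methyl}sulfonyl)-1-phenyl-1H-tetrazole | c1ccc(cc1)-n1nnnc1S(=O)(=O)C[C@H]1[C@]2(C)CC[C@H](OCc3ccccc3)C(C)(C)O[C@H]2CC[C@@]1(C)O[Si](C)(C)C(C)(C)C
F8 | step 27 | (3S,5aS,6S,7S,9aS)-3,7-bis[(tert-butyldimethylsilyl)oxy]-2,2,5a,7-tetramethyldecahydro-1-benzoxepine-6-carbaldehyde | O=C[C@H]1[C@]2(C)CC[C@H](O[Si](C)(C)C(C)(C)C)C(C)(C)O[C@H]2CC[C@]1(C)O[Si](C)(C)C(C)(C)C
F9 | step 29 | (3S,5aS,6S,7S,9aS)-6-[(E)-2-{(3S,5aS,6S,7R,9aS)-3-(benzyloxy)-7-hydroxy-2,2,5a,7-tetramethyldecahydro-1-benzoxepin-6-yl}ethenyl]-2,2,5a,7-tetramethyldecahydro-1-benzoxepine-3,7-diyl diacetate | C(=C/[C@H]1[C@]2(C)CC[C@H](OCc3ccccc3)C(C)(C)O[C@H]2CC[C@@]1(C)O)\[C@H]1[C@]2(C)CC[C@H](OC(C)=O)C(C)(C)O[C@H]2CC[C@]1(C)OC(C)=O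
A1 | alternative 1 | (5aR,9aS)-2,2,5a-trimethyl-5,5a,7,8,9,9a-hexahydro-1-benzoxepin-6(2H)-one | CC1(C)C=CC[C@]2(C)[C@H](CCCC2=O)O1
A2 | alternative 1 | (2R,3S)-2-methyl-3-[(2-methylbut-3-en-2-yl)oxy]-2-(prop-2-en-1-yl)cyclohexan-1-one | C=CC[C@]1(C)[C@H](CCCC1=O)OC(C)(C)C=C
A3 | alternative 2 | (1S,2S,3S,4R)-2,4-dimethyl-3-[(phenylsulfonyl)methyl]-2-{2-[(4S)-2,2,5,5-tetramethyl-1,3-dioxolan-4-yl]ethyl}cyclohexane-1,4-diol | CC1(C)O[C@@H](CC[C@]2(C)[C@@H](O)CC[C@@](C)(O)[C@H]2CS(=O)(=O)c2ccccc2)C(C)(C)O1
A4 | alternative 3 | 5-[(tert-butyldimethylsilyl)oxy]-1,5-dimethylbicyclo[4.2.0]octan-2-one 7,8-cyclic carbonate (cis-fused photoadduct) | O=C1CC[C@@](C)(O[Si](C)(C)C(C)(C)C)[C@@H]2[C@H]3OC(=O)O[C@H]3[C@]12C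
A5 | alternative 3 | (4R)-4-[(tert-butyldimethylsilyl)oxy]-2,4-dimethylcyclohex-2-en-1-one | O=C1CC[C@@](C)(O[Si](C)(C)C(C)(C)C)C=C1C
A6 | alternative 3 | vinylene carbonate (1,3-dioxol-2-one) | O=C1OC=CO1
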